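## Retrosynthetic overview

1. Target ⇐ methanolysis of the six aryl acetates of the endo cycloadduct hexaacetate.
2. The cyclohexene is the only ring made, in the penultimate step: an intermolecular endo Diels–Alder reaction (bonds C1–C6 and C4–C5) on a VANOL boron centre, setting all three stereocentres.
3. Dienophile (morachalcone A triacetate with free 2'-OH) ⇐ Stille prenylation ⇐ BF3 Claisen–Schmidt of 4-acetoxy-2-hydroxy-3-iodoacetophenone with 2,4-diacetoxybenzaldehyde.
4. Diene (peracetylated dehydroprenyl chalcone) ⇐ Suzuki dienylation ⇐ triacetate of the 3'-iodochalcone from 2,4-dihydroxy-3-iodoacetophenone and 4-hydroxybenzaldehyde; the dienyl boronate comes from 2-methylbut-1-en-3-yne and pinacolborane.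
5. Both halves share 2,4-dihydroxy-3-iodoacetophenone (iodination of 2,4-dihydroxyacetophenone); all benzene rings are bought.

Structure reading: the target is the cis,trans (endo-type) adduct, (1S,5S,6R), with C1 carrying the chalcone aryl group, C5 the 2,4-dihydroxyphenyl group and C6 the aroyl group (aroyl cis to the C1 aryl, trans to the C5 aryl).

The route is written for the VANOL enantiomer whose boron complex delivers the (1S,5S,6R) series; the first run shows which one that is.

## Route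

Step 1
Reactants: 1 2,4-dihydroxyacetophenone
Product: 2 1-(2,4-dihydroxy-3-iodophenyl)ethan-1-one
Conditions: I2 (0.4 equiv), HIO3 (0.2 equiv), EtOH/H2O, rt
Reagents that add atoms: iodine, II; iodic acid, O[I](=O)=O
Why: Electrophilic aromatic iodination (iodine with iodic acid as oxidant) goes to C3, the position ortho to both hydroxyl groups and the most activated one; no stereocentre is formed.

Step 2
Reactants: 2 1-(2,4-dihydroxy-3-iodophenyl)ethan-1-one
Product: 3 4-acetyl-3-hydroxy-2-iodophenyl acetate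
Conditions: Ac2O (1.05 equiv), pyridine, CH2Cl2, 0 °C
Reagents that add atoms: acetic anhydride, CC(=O)OC(C)=O
Why: Selective O-acylation, because the 2-OH is tied up in a hydrogen bond to the ketone and stays free while the 4-OH is acetylated.

Step 3
Reactants: 4 2,4-dihydroxybenzaldehyde
Product: 5 4-formyl-1,3-phenylene diacetate
Conditions: Ac2O (2.5 equiv), pyridine, DMAP (cat.), CH2Cl2, 0 °C → rt
Reagents that add atoms: acetic anhydride, CC(=O)OC(C)=O
Why: DMAP-catalysed O-acetylation of both phenols gives an aldehyde whose ortho oxygen is blocked, so the later chalcone cannot close to a flavylium salt under Lewis acid.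

Step 4
Reactants: 3 4-acetyl-3-hydroxy-2-iodophenyl acetate; 5 4-formyl-1,3-phenylene diacetate
Product: 7 (E)-4-[3-(4-acetoxy-2-hydroxy-3-iodophenyl)-3-oxoprop-1-en-1-yl]-1,3-phenylene diacetate, via aldol adduct 6 (not isolated)
Conditions: BF3·OEt2 (1.5 equiv), 1,4-dioxane, rt; aq. NaHCO3 work-up
Reagents that add atoms: none
Why: BF3-promoted Claisen–Schmidt condensation, in which Lewis-acid enolisation of the ketone, aldol addition to 5 and loss of water from 6 give the conjugated E-enone without the base that would cleave the aryl acetates.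

Step 5
Reactants: 7 (E)-4-[3-(4-acetoxy-2-hydroxy-3-iodophenyl)-3-oxoprop-1-en-1-yl]-1,3-phenylene diacetate; 8 tributyl(3-methylbut-2-en-1-yl)stannane
Product: 9 (E)-4-[3-[4-acetoxy-2-hydroxy-3-(3-methylbut-2-en-1-yl)phenyl]-3-oxoprop-1-en-1-yl]-1,3-phenylene diacetate
Conditions: Pd(PPh3)4 (10 mol%), DMF, 90 °C
Reagents that add atoms: none
Why: Migita–Kosugi–Stille coupling under neutral conditions, where zerovalent palladium inserts into the C–I bond and reductive elimination at the less hindered allyl terminus gives the linear prenyl group, leaving acetates, enone and the chelated phenol untouched.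

Step 6
Reactants: 2 1-(2,4-dihydroxy-3-iodophenyl)ethan-1-one; 10 4-hydroxybenzaldehyde
Product: 12 (E)-1-(2,4-dihydroxy-3-iodophenyl)-3-(4-hydroxyphenyl)prop-2-en-1-one, via aldol adduct 11 (not isolated)
Conditions: SOCl2 (0.5 equiv), EtOH, rt
Reagents that add atoms: none
Why: Acid-catalysed Claisen–Schmidt condensation (HCl generated from SOCl2 and EtOH) tolerates free phenols and the aryl iodide, and aldol 11 dehydrates to the E-chalcone.

Step 7
Reactants: 12 (E)-1-(2,4-dihydroxy-3-iodophenyl)-3-(4-hydroxyphenyl)prop-2-en-1-one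
Product: 13 (E)-4-[3-(2,4-diacetoxy-3-iodophenyl)-3-oxoprop-1-en-1-yl]phenyl acetate
Conditions: Ac2O (5 equiv), pyridine, DMAP (cat.), rt → 40 °C
Reagents that add atoms: acetic anhydride, CC(=O)OC(C)=O
Why: Exhaustive DMAP-catalysed acetylation caps all three phenols, including the chelated 2'-OH, so this chalcone cannot bind boron and act as a dienophile later and no free ortho-hydroxy diene is ever generated.

Step 8
Reactants: 14 2-methylbut-1-en-3-yne; 15 pinacolborane
Product: 16 (E)-4,4,5,5-tetramethyl-2-(3-methylbuta-1,3-dien-1-yl)-1,3,2-dioxaborolane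
Conditions: Cp2Zr(H)Cl (10 mol%), Et3N (10 mol%), neat, sealed tube, 60 °C
Reagents that add atoms: none
Why: Cp2Zr(H)Cl-catalysed syn hydroboration of the terminal alkyne is anti-Markovnikov and gives only the E-alkenylboronate, leaving the 1,1-disubstituted alkene alone.

Step 9
Reactants: 13 (E)-4-[3-(2,4-diacetoxy-3-iodophenyl)-3-oxoprop-1-en-1-yl]phenyl acetate; 16 (E)-4,4,5,5-tetramethyl-2-(3-methylbuta-1,3-dien-1-yl)-1,3,2-dioxaborolane
Product: 17 (E)-4-[3-[2,4-diacetoxy-3-((E)-3-methylbuta-1,3-dien-1-yl)phenyl]-3-oxoprop-1-en-1-yl]phenyl acetate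
Conditions: Pd(OAc)2 (5 mol%), SPhos (10 mol%), K3PO4 (2 equiv), toluene, H2O (3 equiv), 60 °C
Reagents that add atoms: none
Why: Suzuki–Miyaura coupling with the bulky electron-rich SPhos ligand handles the doubly ortho-substituted aryl iodide and transfers the dienyl group with retention of E geometry, while the weakly basic, nearly anhydrous phosphate spares the aryl acetates.

Step 10
Reactants: 9 (E)-4-[3-[4-acetoxy-2-hydroxy-3-(3-methylbut-2-en-1-yl)phenyl]-3-oxoprop-1-en-1-yl]-1,3-phenylene diacetate; 17 (E)-4-[3-[2,4-diacetoxy-3-((E)-3-methylbuta-1,3-dien-1-yl)phenyl]-3-oxoprop-1-en-1-yl]phenyl acetate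
Product: 20 (E)-1-{3-[(1S,5S,6R)-6-[4-acetoxy-2-hydroxy-3-(3-methylbut-2-en-1-yl)benzoyl]-5-(2,4-diacetoxyphenyl)-3-methylcyclohex-2-en-1-yl]-2,4-diacetoxyphenyl}-3-(4-acetoxyphenyl)prop-2-en-1-one, via dienophile boron chelate 18 (not isolated), via adduct boron chelate 19 (not isolated)
Conditions: VANOL (1.2 equiv) of the handedness that gives 20, BH3·THF (1.2 equiv), AcOH (1.2 equiv), THF, rt, 1 h; then 9; then 17 (1.5 equiv), rt, 24–48 h; aqueous work-up, chromatography (endo separated from exo)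
Reagents that add atoms: none
Why: Chiral-boron-mediated asymmetric Diels–Alder reaction, in which chelation of the 2'-phenoxide and carbonyl of 9 on the VANOL boron centre (18) activates only this enone; the E-enone geometry fixes the trans C5/C6 relationship, the endo approach places the aroyl group cis to the C1 aryl group, and the VANOL phenyl wall selects the enone face leading to 1S,5S,6R.

Step 11
Reactants: 20 the endo hexaacetate
Product: 21 (E)-1-{3-[(1S,5S,6R)-6-[2,4-dihydroxy-3-(3-methylbut-2-en-1-yl)benzoyl]-5-(2,4-dihydroxyphenyl)-3-methylcyclohex-2-en-1-yl]-2,4-dihydroxyphenyl}-3-(4-hydroxyphenyl)prop-2-en-1-one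
Conditions: K2CO3 (0.5 equiv), degassed MeOH, 0 °C → rt; then dilute aq. HCl to pH 5
Reagents that add atoms: none
Why: Base-catalysed transesterification (Zemplén-type methanolysis) removes all six aryl acetates as methyl acetate under conditions too mild to epimerise C6 or touch the enone, prenyl and cyclohexene double bonds, so the three stereocentres are carried through unchanged.

## Compound list

1 | 2,4-dihydroxyacetophenone | CC(=O)c1ccc(O)cc1O | starting material
2 | 1-(2,4-dihydroxy-3-iodophenyl)ethan-1-one | CC(=O)c1ccc(O)c(I)c1O | intermediate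
3 | 4-acetyl-3-hydroxy-2-iodophenyl acetate | CC(=O)Oc1ccc(C(C)=O)c(O)c1I | intermediate
4 | 2,4-dihydroxybenzaldehyde | O=Cc1ccc(O)cc1O | starting material
5 | 4-formyl-1,3-phenylene diacetate | CC(=O)Oc1ccc(C=O)c(OC(C)=O)c1 | intermediate
6 | 4-[3-(4-acetoxy-2-hydroxy-3-iodophenyl)-1-hydroxy-3-oxopropyl]-1,3-phenylene diacetate (racemic aldol adduct, not isolated) | CC(=O)Oc1ccc(C(O)CC(=O)c2ccc(OC(C)=O)c(I)c2O)c(OC(C)=O)c1 | intermediate
7 | (E)-4-[3-(4-acetoxy-2-hydroxy-3-iodophenyl)-3-oxoprop-1-en-1-yl]-1,3-phenylene diacetate | CC(=O)Oc1ccc(/C=C/C(=O)c2ccc(OC(C)=O)c(I)c2O)c(OC(C)=O)c1 | intermediate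
8 | tributyl(3-methylbut-2-en-1-yl)stannane | CCCC[Sn](CCCC)(CCCC)CC=C(C)C | starting material
9 | (E)-4-[3-[4-acetoxy-2-hydroxy-3-(3-methylbut-2-en-1-yl)phenyl]-3-oxoprop-1-en-1-yl]-1,3-phenylene diacetate (dienophile) | CC(=O)Oc1ccc(/C=C/C(=O)c2ccc(OC(C)=O)c(CC=C(C)C)c2O)c(OC(C)=O)c1 | intermediate
10 | 4-hydroxybenzaldehyde | O=Cc1ccc(O)cc1 | starting material
11 | 1-(2,4-dihydroxy-3-iodophenyl)-3-hydroxy-3-(4-hydroxyphenyl)propan-1-one (racemic aldol adduct, not isolated) | O=C(CC(O)c1ccc(O)cc1)c1ccc(O)c(I)c1O | intermediate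
12 | (E)-1-(2,4-dihydroxy-3-iodophenyl)-3-(4-hydroxyphenyl)prop-2-en-1-one | O=C(/C=C/c1ccc(O)cc1)c1ccc(O)c(I)c1O | intermediate
13 | (E)-4-[3-(2,4-diacetoxy-3-iodophenyl)-3-oxoprop-1-en-1-yl]phenyl acetate | CC(=O)Oc1ccc(/C=C/C(=O)c2ccc(OC(C)=O)c(I)c2OC(C)=O)cc1 | intermediate
14 | 2-methylbut-1-en-3-yne | C#CC(C)=C | starting material
15 | pinacolborane (4,4,5,5-tetramethyl-1,3,2-dioxaborolane) | CC1(C)OBOC1(C)C | starting material
16 | (E)-4,4,5,5-tetramethyl-2-(3-methylbuta-1,3-dien-1-yl)-1,3,2-dioxaborolane | CC(=C)/C=C/B1OC(C)(C)C(C)(C)O1 | intermediate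
17 | (E)-4-[3-[2,4-diacetoxy-3-((E)-3-methylbuta-1,3-dien-1-yl)phenyl]-3-oxoprop-1-en-1-yl]phenyl acetate (diene) | CC(=O)Oc1ccc(/C=C/C(=O)c2ccc(OC(C)=O)c(/C=C/C(C)=C)c2OC(C)=O)cc1 | intermediate
18 | spiro borate in which the 2'-phenoxide and carbonyl oxygen of 9 chelate the boron atom of the VANOL boron unit (not isolated; the axis of the binaphthyl cannot be written in SMILES) | CC(=O)Oc1ccc(/C=C/C2=[O+][B-]3(Oc4c(-c5c(O3)c6ccccc6cc5-c5ccccc5)c(-c5ccccc5)cc5ccccc45)Oc3c(CC=C(C)C)c(OC(C)=O)ccc23)c(OC(C)=O)c1 | intermediate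
19 | the corresponding VANOL spiro borate of cycloadduct 20, (1S,5S,6R) (not isolated; binaphthyl axis not written in SMILES) | CC(C)=CCc1c(OC(C)=O)ccc2c1O[B-]1(Oc3c(-c4c(O1)c5ccccc5cc4-c4ccccc4)c(-c4ccccc4)cc4ccccc34)[O+]=C2[C@H]1[C@@H](c3c(OC(C)=O)ccc(C(=O)/C=C/c4ccc(OC(C)=O)cc4)c3OC(C)=O)C=C(C)C[C@@H]1c1ccc(OC(C)=O)cc1OC(C)=O | intermediate
20 | (E)-1-{3-[(1S,5S,6R)-6-[4-acetoxy-2-hydroxy-3-(3-methylbut-2-en-1-yl)benzoyl]-5-(2,4-diacetoxyphenyl)-3-methylcyclohex-2-en-1-yl]-2,4-diacetoxyphenyl}-3-(4-acetoxyphenyl)prop-2-en-1-one (endo hexaacetate) | CC(C)=CCc1c(OC(C)=O)ccc(C(=O)[C@H]2[C@@H](c3c(OC(C)=O)ccc(C(=O)/C=C/c4ccc(OC(C)=O)cc4)c3OC(C)=O)C=C(C)C[C@@H]2c2ccc(OC(C)=O)cc2OC(C)=O)c1O | intermediate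
21 | (E)-1-{3-[(1S,5S,6R)-6-[2,4-dihydroxy-3-(3-methylbut-2-en-1-yl)benzoyl]-5-(2,4-dihydroxyphenyl)-3-methylcyclohex-2-en-1-yl]-2,4-dihydroxyphenyl}-3-(4-hydroxyphenyl)prop-2-en-1-one (CNP0283121.1) | CC(C)=CCc1c(O)ccc(C(=O)[C@H]2[C@@H](c3c(O)ccc(C(=O)/C=C/c4ccc(O)cc4)c3O)C=C(C)C[C@@H]2c2ccc(O)cc2O)c1O | target

## Step count and risks

Total: 11 steps. Longest linear sequence: 6 steps (1 → 2 → 3 → 7 → 9 → 20 → 21; the diene arm 1 → 2 → 12 → 13 → 17 → 20 → 21 is equally long).

The three steps most likely to fail: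

Step 10 (asymmetric Diels–Alder). The endo/exo ratio and the level and sense of enantioinduction are substrate-dependent. The fallback sets out from 9 and 17 and replaces asymmetric induction by a racemic cycloaddition followed by resolution. Silica-supported zerovalent silver nanoparticles (Ag on SiO2, 0.5 mol% Ag) in CH2Cl2 at 50 °C promote the cycloaddition of the 2'-hydroxychalcone, normally with the endo isomer favoured. After chromatographic removal of the exo isomer this gives the racemic endo hexaacetate F1. Preparative HPLC on an amylose tris(3,5-dimethylphenylcarbamate) phase then delivers the (1S,5S,6R) enantiomer, and the route is rejoined at 20.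

Step 4 (BF3 aldol in the presence of three aryl acetates and a chelating 2-hydroxyacetophenone). Acetyl loss or a stalled boron chelate is possible. The fallback sets out from 3 and builds the enone by olefination instead of aldol condensation. CuBr2 in EtOAc/CHCl3 at reflux gives 4-(2-bromoacetyl)-3-hydroxy-2-iodophenyl acetate F2. PPh3 in toluene at rt converts it to the phosphonium bromide F3. Et3N in CH2Cl2 liberates the stabilised acyl ylide F4, which is heated with aldehyde 5 in toluene (E-selective Wittig reaction under neutral conditions). The route is rejoined at 7.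

Step 9 (Suzuki coupling of a doubly ortho-substituted aryl iodide that carries base-labile acetates). Slow oxidative addition or acetate cleavage is possible. The fallback sets out from 13 and builds the diene in two stages. Heck coupling with 2-methylbut-3-en-2-ol (Pd(OAc)2, Bu4NCl, NaHCO3, DMF, 70 °C) gives the tertiary allylic alcohol F5. MsCl/Et3N in CH2Cl2 at 0 °C converts this through the tertiary mesylate F6, which eliminates in the flask toward a methyl group, the only position with β-hydrogens that can give a diene. The route is rejoined at 17.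

## Further compounds

F1 | step 10 | racemic endo hexaacetate (20 together with its mirror image) | CC(C)=CCc1c(OC(C)=O)ccc(C(=O)[C@H]2[C@@H](c3c(OC(C)=O)ccc(C(=O)/C=C/c4ccc(OC(C)=O)cc4)c3OC(C)=O)C=C(C)C[C@@H]2c2ccc(OC(C)=O)cc2OC(C)=O)c1O.CC(C)=CCc1c(OC(C)=O)ccc(C(=O)[C@@H]2[C@H](c3c(OC(C)=O)ccc(C(=O)/C=C/c4ccc(OC(C)=O)cc4)c3OC(C)=O)C=C(C)C[C@H]2c2ccc(OC(C)=O)cc2OC(C)=O)c1O
F2 | step 4 | 4-(2-bromoacetyl)-3-hydroxy-2-iodophenyl acetate | CC(=O)Oc1ccc(C(=O)CBr)c(O)c1I
F3 | step 4 | [2-(4-acetoxy-2-hydroxy-3-iodophenyl)-2-oxoethyl]triphenylphosphonium bromide | CC(=O)Oc1ccc(C(=O)C[P+](c2ccccc2)(c2ccccc2)c2ccccc2)c(O)c1I.[Br-]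
F4 | step 4 | 3-hydroxy-2-iodo-4-[(triphenylphosphoranylidene)acetyl]phenyl acetate (stabilised ylide) | CC(=O)Oc1ccc(C(=O)C=P(c2ccccc2)(c2ccccc2)c2ccccc2)c(O)c1I
F5 | step 9 | (E)-4-[3-[2,4-diacetoxy-3-((E)-3-hydroxy-3-methylbut-1-en-1-yl)phenyl]-3-oxoprop-1-en-1-yl]phenyl acetate | CC(=O)Oc1ccc(/C=C/C(=O)c2ccc(OC(C)=O)c(/C=C/C(C)(C)O)c2OC(C)=O)cc1
F6 | step 9 | methanesulfonate of F5 (tertiary allylic mesylate, not isolated) | CC(=O)Oc1ccc(/C=C/C(=O)c2ccc(OC(C)=O)c(/C=C/C(C)(C)OS(C)(=O)=O)c2OC(C)=O)cc1
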